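Ring B (C5–C10, the ring that carries the isopropylidene) is closed at C7–C8 before ring C exists. In one operation an allylic alcohol is oxidised to a vinyl ketone and its nitronate cyclises 6-endo. The step exploits two features: C5, the later isopropylidene carbon, is a ketone at this stage and makes C7 electrophilic; C8, the ring-fusion CH between the quaternary carbons C9 and C14, can be carried as a nitro-bearing carbon, a masked ketone. The precursor is an acyclic γ-nitro allylic alcohol whose C9 and C10 stereocentres come from an organocatalytic aldehyde–nitroalkene Michael addition. Nef reaction, Robinson annulation of ring C, reductive benzylation, McMurry isopropylidenation and phenol oxidation follow.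

Key step: step 4

Numbering used throughout: ring B = C5 (isopropylidene carbon; C4 carries the two methyls), C6, C7, C8 (ring-fusion H), C9 (angular methyl), C10 (H and the side chain C1–C2–C3). Ring C = C8, C9, C11, C12, C13 (secondary methyl), C14 (methyl and the arylmethyl group). β is the face of the C9 methyl.

Remark: 5-[(tert-butyldimethylsilyl)oxy]pentanal is taken as a catalogue compound (otherwise one oxidation from catalogue 5-[(tert-butyldimethylsilyl)oxy]pentan-1-ol).

**Step 1**
Reactants: 1 nitromethane; 2 acetaldehyde
Product: 5 (E)-1-nitroprop-1-ene, via 1-nitropropan-2-ol 3 (not isolated), via 1-nitropropan-2-yl methanesulfonate 4 (not isolated)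
Conditions: MeNO2 (excess), NaOH (cat.), MeOH, 0 °C; concentrate; then MsCl, Et3N, CH2Cl2, 0 °C; distil
Reagents that add atoms: none
Why: Henry (nitroaldol) addition followed by mesylation and base-induced elimination should give the conjugated nitroalkene as the more stable (E) isomer.

**Step 2**
Reactants: 5 (E)-1-nitroprop-1-ene; 6 5-[(tert-butyldimethylsilyl)oxy]pentanal
Product: 7 (2S,3S)-2-{3-[(tert-butyldimethylsilyl)oxy]propyl}-3-methyl-4-nitrobutanal
Conditions: (R)-α,α-diphenylprolinol trimethylsilyl ether (10 mol%), 4-nitrophenol (10 mol%), toluene, 0 °C → rt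
Reagents that add atoms: none
Why: Enamine-catalysed Michael addition of an aldehyde to a nitroalkene, in which the bulky diarylsilyloxymethyl group of the (R)-catalyst shields one face of the (E)-enamine; by analogy with the propanal–nitrostyrene case this should set C10 as (S) and place the C9 methyl syn.

**Step 3**
Reactants: 7 the γ-nitro aldehyde
Product: 8 (4S,5S)-4-{3-[(tert-butyldimethylsilyl)oxy]propyl}-5-methyl-6-nitrohex-1-en-3-ol (both carbinol epimers)
Conditions: CH2=CHMgBr (1.2 equiv), THF, −78 °C; aq. NH4Cl
Reagents that add atoms: vinylmagnesium bromide, C=C[Mg]Br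
Why: Grignard 1,2-addition to the aldehyde should outrun the kinetically slow deprotonation of the nitroalkane at −78 °C; the new carbinol centre (C5) is uncontrolled and is removed by the oxidation in step 4.

**Step 4**
Reactants: 8 the γ-nitro allylic alcohol
Product: 10 (2S,3S)-2-{3-[(tert-butyldimethylsilyl)oxy]propyl}-3-methyl-4-nitrocyclohexan-1-one, via nitro vinyl ketone 9 (not isolated)
Conditions: Dess–Martin periodinane, NaHCO3, CH2Cl2, 0 °C → rt; filter; then dilute with CH2Cl2 (0.01 M), DBU (0.3 equiv), 0 °C → rt
Reagents that add atoms: none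
Why: Oxidation gives vinyl ketone 9, and DBU deprotonates only the primary nitro group (far more acidic than the ketone α-hydrogen at C10) to the nitronate, whose carbon C8 adds to the enone terminus C7. The closest known reaction type is the intramolecular nitro-Michael (nitronate conjugate addition) cyclisation to 4-nitrocyclohexanones. Ring B (C5–C6–C7–C8–C9–C10) closes in the 6-endo-trig mode, with the carbonyl carbon C5 inside the new ring. The new stereocentre C8 needs no control, because it equilibrates through the nitronate and is erased in step 6; C9 and C10 come from 7, and any base-induced epimerisation at C10 only returns the more stable 2,3-trans isomer that is already present. The step needs ring closure over intermolecular Michael oligomerisation and C- over O-attack of the nitronate, which high dilution, catalytic base and the unstrained six-membered transition state should secure.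

**Step 5**
Reactants: 10 the nitro cyclohexanone
Product: 11 tert-butyldimethyl{3-[(6S,7S)-7-methyl-8-nitro-1,4-dioxaspiro[4.5]decan-6-yl]propoxy}silane
Conditions: (Me3SiOCH2)2, Me3SiOTf (5 mol%), CH2Cl2, −78 → −20 °C; pyridine
Reagents that add atoms: 1,2-bis(trimethylsilyloxy)ethane, C[Si](C)(C)OCCO[Si](C)(C)C
Why: Silyl-triflate-catalysed ketalisation under aprotic conditions spares the silyl ether; C5 is the only carbonyl present because C8 is still at the nitro stage, so the two later ketones are differentiated without a selectivity problem.

**Step 6**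
Reactants: 11 the nitro ketal
Product: 13 (6S,7S)-6-{3-[(tert-butyldimethylsilyl)oxy]propyl}-7-methyl-1,4-dioxaspiro[4.5]decan-8-one, via potassium nitronate 12 (not isolated)
Conditions: KOH, MeOH, 0 °C; then KMnO4, MgSO4, H2O, 0 °C
Reagents that add atoms: potassium permanganate, [K+].[O-][Mn](=O)(=O)=O
Why: Oxidative Nef reaction, in which permanganate cleaves the C=N bond of the nitronate to the C8 ketone under basic conditions that keep the dioxolane and the silyl ether; C9 becomes epimerisable, which is without consequence.

**Step 7**
Reactants: 13 the ring B ketone; 14 pent-1-en-3-one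
Product: 16 ketal enone (octalone; C9 methyl cis to the C10 chain), via Michael diketone 15 (not isolated)
Conditions: 14 (1.5 equiv), KOt-Bu (0.2 equiv), t-BuOH/THF, 0 °C → rt; then NaOMe, MeOH, 65 °C
Reagents that add atoms: none
Why: Robinson annulation, in which the more substituted enolate adds through C9 to the enone anti to the neighbouring C10 chain (held pseudoaxial by allylic 1,2-strain with the C9 methyl), so the quaternary centre C9 forms with its methyl cis to the chain; aldol condensation of C14 onto C8 then gives the C8=C14 enone.

**Step 8**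
Reactants: 17 2,6-dimethylanisole
Product: 18 1-(bromomethyl)-2-methoxy-3-methylbenzene
Conditions: N-bromosuccinimide (1.0 equiv), AIBN (cat.), PhCF3, 80 °C
Reagents that add atoms: N-bromosuccinimide, O=C1CCC(=O)N1Br
Why: Wohl–Ziegler radical benzylic bromination; the two methyl groups are equivalent, and one equivalent of reagent in a non-polar solvent should limit dibromination and ring bromination.

**Step 9**
Reactants: 16 the ketal enone; 18 1-(bromomethyl)-2-methoxy-3-methylbenzene
Product: 20 benzylated trans-decalone, via lithium enolate 19 (not isolated)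
Conditions: Li (2.3 equiv), NH3(l)/THF, t-BuOH (1.0 equiv), −78 °C; isoprene; then 18 (2 equiv), THF, −78 → −33 °C; NH4Cl
Reagents that add atoms: none
Why: Dissolving-metal reductive alkylation, in which axial protonation of the β-carbon C8 gives the trans-fused lithium enolate and this is benzylated regiospecifically at C14 from the face opposite the axial C9 methyl, so 8-H and the C14 benzyl group both end anti to the C9 methyl.

**Step 10**
Reactants: 20 the benzylated decalone
Product: 21 C13 exocyclic methylene compound
Conditions: Ph3PCH3Br (4 equiv), KOt-Bu (3.8 equiv), toluene, 90 °C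
Reagents that add atoms: methyltriphenylphosphonium bromide, C[P+](c1ccccc1)(c1ccccc1)c1ccccc1.[Br-]
Why: Wittig methylenation with the non-stabilised ylide at elevated temperature, the standard answer to a hindered ketone next to a quaternary carbon.

**Step 11**
Reactants: 21 the exocyclic alkene
Product: 22 13β-methyl decalin (ketal and silyl ether intact)
Conditions: H2 (1 atm), PtO2, EtOAc, rt
Reagents that add atoms: none
Why: Heterogeneous hydrogenation should deliver hydrogen to the exocyclic alkene from the α face, opposite the axial C14 methyl, so the new C13 methyl is equatorial and syn to the C14 methyl.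

**Step 12**
Reactants: 22 the ketal
Product: 23 C5 ketone (silyl ether retained)
Conditions: PPTS (0.3 equiv), acetone/H2O (9:1), 50 °C
Reagents that add atoms: water, O
Why: Mild acid-catalysed ketal hydrolysis frees the C5 ketone while the primary silyl ether survives; C10, now α to the ketone, already holds the thermodynamically preferred equatorial chain.

**Step 13**
Reactants: 23 the C5 ketone
Product: 24 C5 isopropylidene compound (silyl ether)
Conditions: TiCl4, Zn, pyridine, THF, reflux; then 23 and acetone (10 equiv) by slow addition, reflux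
Reagents that add atoms: acetone, CC(C)=O
Why: Mixed McMurry coupling with excess acetone, in which deoxygenation of the titanium pinacolate is irreversible, so the strained tetrasubstituted alkene (allylic strain with the equatorial C10 chain) forms under kinetic control on a non-basic reagent.

**Step 14**
Reactants: 24 the silyl ether
Product: 27 anisole carboxylic acid, via primary alcohol 25 (not isolated), via aldehyde 26 (not isolated)
Conditions: TBAF, THF, rt; then MeCN/H2O, TEMPO (20 mol%), PhI(OAc)2 (2.5 equiv), rt
Reagents that add atoms: water, O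
Why: Fluoride desilylation followed by oxoammonium (TEMPO) oxidation of the primary alcohol through the aldehyde hydrate to the acid, under conditions that should leave the tetrasubstituted alkene and the anisole untouched.

**Step 15**
Reactants: 27 the anisole acid
Product: 28 phenol acid
Conditions: NaSEt (6 equiv), DMF, 130 °C; aq. HCl
Reagents that add atoms: none
Why: SN2 demethylation of the aryl methyl ether by thiolate; basic conditions are chosen because acid would promote cyclisation of the phenol onto the isopropylidene.

**Step 16**
Reactants: 28 the phenol acid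
Product: 29 target
Conditions: Co(salen) (C16H14CoN2O2, the divalent cobalt complex of N,N'-bis(salicylidene)ethylenediamine; 10 mol%), O2 (1 atm), DMF, rt
Reagents that add atoms: dioxygen, O=O
Why: Cobalt–salen-catalysed aerobic oxidation of a 2,6-dialkylphenol at its free para position should give the 2,6-disubstituted 1,4-benzoquinone.

**Compound list**

1 | nitromethane | C[N+](=O)[O-] | starting material
2 | acetaldehyde | CC=O | starting material
3 | 1-nitropropan-2-ol (racemic; not isolated) | CC(O)C[N+](=O)[O-] | intermediate
4 | 1-nitropropan-2-yl methanesulfonate (racemic; not isolated) | CC(OS(C)(=O)=O)C[N+](=O)[O-] | intermediate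
5 | (E)-1-nitroprop-1-ene | C/C=C/[N+](=O)[O-] | intermediate
6 | 5-[(tert-butyldimethylsilyl)oxy]pentanal | O=CCCCCO[Si](C)(C)C(C)(C)C | starting material
7 | (2S,3S)-2-{3-[(tert-butyldimethylsilyl)oxy]propyl}-3-methyl-4-nitrobutanal (syn; C2 is the later C10, C3 the later C9) | O=C[C@@H](CCCO[Si](C)(C)C(C)(C)C)[C@H](C)C[N+](=O)[O-] | intermediate
8 | (4S,5S)-4-{3-[(tert-butyldimethylsilyl)oxy]propyl}-5-methyl-6-nitrohex-1-en-3-ol (both C3 epimers) | C=CC(O)[C@@H](CCCO[Si](C)(C)C(C)(C)C)[C@H](C)C[N+](=O)[O-] | intermediate
9 | (4S,5S)-4-{3-[(tert-butyldimethylsilyl)oxy]propyl}-5-methyl-6-nitrohex-1-en-3-one (not isolated) | C=CC(=O)[C@@H](CCCO[Si](C)(C)C(C)(C)C)[C@H](C)C[N+](=O)[O-] | intermediate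
10 | (2S,3S)-2-{3-[(tert-butyldimethylsilyl)oxy]propyl}-3-methyl-4-nitrocyclohexan-1-one (2,3-trans; both C4 epimers) | O=C1CCC([N+](=O)[O-])[C@@H](C)[C@@H]1CCCO[Si](C)(C)C(C)(C)C | intermediate
11 | tert-butyldimethyl{3-[(6S,7S)-7-methyl-8-nitro-1,4-dioxaspiro[4.5]decan-6-yl]propoxy}silane (both C8 epimers) | C12(OCCO1)CCC([N+](=O)[O-])[C@@H](C)[C@@H]2CCCO[Si](C)(C)C(C)(C)C | intermediate
12 | potassium nitronate of 11 (not isolated) | C12(OCCO1)CCC(=[N+]([O-])[O-])[C@@H](C)[C@@H]2CCCO[Si](C)(C)C(C)(C)C.[K+] | intermediate
13 | (6S,7S)-6-{3-[(tert-butyldimethylsilyl)oxy]propyl}-7-methyl-1,4-dioxaspiro[4.5]decan-8-one (C7 epimerisable) | C12(OCCO1)CCC(=O)[C@@H](C)[C@@H]2CCCO[Si](C)(C)C(C)(C)C | intermediate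
14 | pent-1-en-3-one (ethyl vinyl ketone) | C=CC(=O)CC | starting material
15 | Michael diketone: 13 carrying a 3-oxopentyl group on C9, trans to the C10 chain (not isolated) | CCC(=O)CC[C@]1(C)C(=O)CCC2(OCCO2)[C@H]1CCCO[Si](C)(C)C(C)(C)C | intermediate
16 | ketal enone: C13 ketone conjugated with C8=C14 (C14 methyl); 9β-methyl cis to the 10β-[3-(silyloxy)propyl] chain; C5 ethylene ketal | CC1=C2CCC3(OCCO3)[C@@H](CCCO[Si](C)(C)C(C)(C)C)[C@]2(C)CCC1=O | intermediate
17 | 2,6-dimethylanisole | COc1c(C)cccc1C | starting material
18 | 1-(bromomethyl)-2-methoxy-3-methylbenzene | COc1c(C)cccc1CBr | intermediate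
19 | lithium C13–C14 enolate of the trans-fused decalin, 8-H α (not isolated) | [Li+].CC1=C([O-])CC[C@@]2(C)[C@H](CCCO[Si](C)(C)C(C)(C)C)C3(OCCO3)CC[C@H]12 | intermediate
20 | trans-decalone: C13 ketone; C14 with β-methyl and α-(2-methoxy-3-methylbenzyl); 8-H α; 9-methyl β; 10-chain β; C5 ethylene ketal; silyl ether | COc1c(C)cccc1C[C@]2(C)[C@H]3CCC4(OCCO4)[C@@H](CCCO[Si](C)(C)C(C)(C)C)[C@]3(C)CCC2=O | intermediate
21 | as 20 with C13=CH2 in place of the ketone | COc1c(C)cccc1C[C@]2(C)[C@H]3CCC4(OCCO4)[C@@H](CCCO[Si](C)(C)C(C)(C)C)[C@]3(C)CCC2=C | intermediate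
22 | as 21 with a 13β-methyl group (13-H α) | COc1c(C)cccc1C[C@]2(C)[C@H]3CCC4(OCCO4)[C@@H](CCCO[Si](C)(C)C(C)(C)C)[C@]3(C)CC[C@H]2C | intermediate
23 | as 22 with a C5 ketone in place of the ketal | COc1c(C)cccc1C[C@]2(C)[C@H]3CCC(=O)[C@@H](CCCO[Si](C)(C)C(C)(C)C)[C@]3(C)CC[C@H]2C | intermediate
24 | as 23 with a C5 isopropylidene group in place of the ketone | COc1c(C)cccc1C[C@]2(C)[C@H]3CCC(=C(C)C)[C@@H](CCCO[Si](C)(C)C(C)(C)C)[C@]3(C)CC[C@H]2C | intermediate
25 | primary alcohol from 24 (not isolated) | COc1c(C)cccc1C[C@]2(C)[C@H]3CCC(=C(C)C)[C@@H](CCCO)[C@]3(C)CC[C@H]2C | intermediate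
26 | aldehyde from 25 (not isolated) | COc1c(C)cccc1C[C@]2(C)[C@H]3CCC(=C(C)C)[C@@H](CCC=O)[C@]3(C)CC[C@H]2C | intermediate
27 | anisole carboxylic acid: the target skeleton with a 2-methoxy-3-methylphenyl ring | COc1c(C)cccc1C[C@]2(C)[C@H]3CCC(=C(C)C)[C@@H](CCC(=O)O)[C@]3(C)CC[C@H]2C | intermediate
28 | phenol acid: the target skeleton with a 2-hydroxy-3-methylphenyl ring | Cc1cccc(C[C@]2(C)[C@H]3CCC(=C(C)C)[C@@H](CCC(=O)O)[C@]3(C)CC[C@H]2C)c1O | intermediate
29 | target | CC1=CC(=O)C=C(C[C@]2(C)[C@H]3CCC(=C(C)C)[C@@H](CCC(=O)O)[C@]3(C)CC[C@H]2C)C1=O | target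

**Step count and risks**

Total step count: 16. Longest linear sequence: 15 steps (steps 1–7 and 9–16); step 8 is a one-step branch.

Steps most likely to fail:

1. Step 13 (mixed McMurry). The cross-coupling may stall at the hindered C5 ketone while acetone couples with itself. Lewis-acid-promoted enolisation at C10 could also feed a less strained C10-epimeric alkene. The fallback sets out from 23 and comes back at 24. Kinetic deprotonation at C6 (KN(SiMe3)2, THF, −78 °C) and trapping with PhNTf2 should give the C5–C6 enol triflate F1. Suzuki–Miyaura coupling with isopropenylboronic acid pinacol ester (Pd(PPh3)4, a zerovalent palladium complex; K3PO4; dioxane/H2O) should give the cross-conjugated diene F2. Chromium-catalysed 1,4-hydrogenation ((η6-naphthalene)Cr(CO)3, H2, THF) then adds hydrogen to C6 and to the terminal methylene carbon, which gives 24 without ever enolising towards C10.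

2. Step 7 (Robinson annulation). The Michael addition may take place at the unhindered α-carbon C7 instead of C9, or syn to the C10 chain, and the vinyl ketone may polymerise under base. The fallback sets out from 13 and comes back at 16. Me3SiCl, Et3N, DMF at 130 °C should give the more substituted silyl enol ether F3. MeLi (THF, 0 °C) releases the C9 lithium enolate regiospecifically, and this is added at −78 °C to 2-(trimethylsilyl)pent-1-en-3-one (CCC(=O)C(=C)[Si](C)(C)C), a non-polymerising acceptor, to give the α-silyl diketone F4. KOH in MeOH then removes silicon and effects the aldol condensation to 16.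

3. Step 11 (hydrogenation). Hydrogen may be delivered in part from the β face, which would give the axial C13 methyl epimer. The fallback sets out from 21 and comes back at 22 and makes no new compound (F0). It replaces surface hydrogenation by a hydrogen-atom-transfer hydrogenation (Mn(dpm)3, tris(dipivaloylmethanato)manganese; PhSiH3; t-BuOOH; i-PrOH; rt). The tertiary C13 radical formed by stepwise hydrogen-atom transfer should collapse to the thermodynamically preferred equatorial methyl isomer.

**Further compounds**

F1 | step 13 | C5–C6 enol triflate of 23 | COc1c(C)cccc1C[C@]2(C)[C@H]3CC=C(OS(=O)(=O)C(F)(F)F)[C@@H](CCCO[Si](C)(C)C(C)(C)C)[C@]3(C)CC[C@H]2C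
F2 | step 13 | C5-isopropenyl C5–C6 diene | COc1c(C)cccc1C[C@]2(C)[C@H]3CC=C(C(C)=C)[C@@H](CCCO[Si](C)(C)C(C)(C)C)[C@]3(C)CC[C@H]2C
F3 | step 7 | C8–C9 trimethylsilyl enol ether of 13 | C[Si](C)(C)OC1=C(C)[C@H](CCCO[Si](C)(C)C(C)(C)C)C2(OCCO2)CC1
F4 | step 7 | α-trimethylsilyl analogue of diketone 15 | CCC(=O)C(C[C@]1(C)C(=O)CCC2(OCCO2)[C@H]1CCCO[Si](C)(C)C(C)(C)C)[Si](C)(C)C
F0 | step 11 | none | none
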